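The starting material charged is a fixed sum: whatever leaves it sits in target or on the way to side product through intermediate A, so I follow how that split falls.

| flask | starting material | partner | temperature | remark | time |
|---|---|---|---|---|---|
| Sunday's | 0.014 M | 0.70 equiv | 20 °C | run made earlier |  |
| Friday's | 0.022 M | 0.70 equiv | 35 °C | run made earlier |  |
| Thursday's | 0.010 M | 0.35 equiv | 20 °C | run made earlier |  |
| alpha | 0.010 M | 0.700 equiv | 25 °C |  | 2.5 h |
| gamma | 0.010 M | 0.700 equiv | 45 °C |  | 2.5 h |

Sunday's run (percent of the starting material charged)

| time / h | intermediate C / % | starting material / % | target / % | intermediate A / % | side product / % |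
|---|---|---|---|---|---|
| 0.500 | 0 | 87.4 | 6.6 | 5.4 | 0 |
| 1.00 | 0.4 | 77.1 | 12.0 | 9.4 | 0.5 |
| 1.50 | 0 | 68.8 | 16.9 | 12.2 | 0.1 |
| 2.00 | 0.5 | 61.6 | 21.0 | 14.1 | 0.2 |
| 2.50 | 0.8 | 56.1 | 23.9 | 16.0 | 0 |

Friday's run (percent of the starting material charged)

| time / min | intermediate C / % | starting material / % | target / % | intermediate A / % | side product / % |
|---|---|---|---|---|---|
| 8.00 | 0 | 80.3 | 11.2 | 7.0 | 0.1 |
| 15.0 | 0 | 68.3 | 18.1 | 10.6 | 0.2 |
| 25.0 | 0.1 | 55.1 | 25.6 | 14.0 | 0.2 |
| 50.0 | 1.6 | 35.8 | 35.5 | 14.3 | 1.8 |
| 90.0 | 5.9 | 20.3 | 43.6 | 9.4 | 6.8 |

Thursday's run (percent of the starting material charged)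

| time / h | intermediate C / % | starting material / % | target / % | intermediate A / % | side product / % |
|---|---|---|---|---|---|
| 0.200 | 0.1 | 97.0 | 0.9 | 2.4 | 0 |
| 0.417 | 0 | 92.6 | 2.0 | 4.7 | 0 |
| 0.667 | 0 | 88.9 | 3.3 | 7.3 | 0.2 |
| 1.33 | 0 | 79.8 | 6.5 | 12.1 | 0 |
| 2.50 | 0.4 | 67.5 | 9.9 | 17.5 | 0.2 |

(scatter of a reading: 0.3 percentage points)

- which of these there is most of at the end, counted by the starting material in it, alpha (intermediate C / starting material / intermediate A / side product / target)
- which of these there is most of at the end, counted by the starting material in it, gamma (intermediate C / starting material / intermediate A / side product / target)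
- final amount of the leader among these, as a percentage of the starting material charged, in alpha
- final amount of the leader among these, as a percentage of the starting material charged, in gamma

- the earlier runs were read with a standard deviation of 0.3 percentage points
- a reading or a percentage of target counts all its forms, free or not
- a reading of intermediate C is of its free form alone

Friday's first readings, at 8.00 min, give 9.62 mM for the crossing concentration, the [partner] at which both exits from starting material run equally, reckoned as charged [partner] times intermediate A over target. It is the zero of a selectivity scale. Sunday's first readings give 8.02 mM and Thursday's 9.33 mM, so I treat it as a rough reading.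

Gamma starts at 7.00 mM of partner, below the crossing, so target takes under half of what leaves. I take gamma's starting material as nearly consumed and solve two extremes. If [partner] never fell, target would take 42.1 %. If [partner] sat from the outset at what that much target leaves, 2.79 mM, target would take 22.5 %. The real [partner] runs between them, so I commit to the midpoint, 32.3 %. Side product then leads gamma if about half of the remainder arrives, and Friday's already shows 6.8 % of side product at 90.0 min and 35 °C. In alpha I expect starting material to lead, since Sunday's, at 20 °C, still held 56.1 % of it at 2.50 h, more than its target at 23.9 %, and alpha stands at 25 °C.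

The forecast says starting material at 42 % for alpha, and side product at 48 % for gamma, with gamma's target stopping “because the two paths compete”.

The flasks give starting material at 44.4 % in alpha, and side product at 47.7 % in gamma, with target at 34.2 %.

    crystals ⇌ target, rate k1*(cs1 - [target]) while solid is left; crystals form when [target] > cs1 (solubility = 6.50 mM, k = 19.0 h⁻¹)
    intermediate A → intermediate B (k = 0.370 h⁻¹, Ea = 104 kJ mol⁻¹)
    intermediate B ⇌ intermediate C (K = 2.50, k = 0.160 h⁻¹, Ea = 98.0 kJ mol⁻¹, ΔH = −27.0 kJ mol⁻¹)
    intermediate D → side product (k = 5.80 h⁻¹, Ea = 91.0 kJ mol⁻¹)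
    starting material + partner → target (k = 26.0 L mol⁻¹ h⁻¹, Ea = 71.0 kJ mol⁻¹)
    starting material ⇌ intermediate A (K = 1.10, k = 0.230 h⁻¹, Ea = 88.0 kJ mol⁻¹, ΔH = −3.00 kJ mol⁻¹)
    intermediate B → intermediate D (k = 0.190 h⁻¹, Ea = 86.0 kJ mol⁻¹)
    (constants at 25 °C)

Held constant and summed over a whole run, the crossing becomes the share of starting material that went elsewhere than target, times its charge, over the logarithm of charged partner to partner left. For gamma that gives 9.69 mM. The forecast's leader for gamma loses its place in the same flask run at 30 °C: the crossing there comes to 7.39 mM, the leader is target at 30.0 %, and side product stands at 6.40 %.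

(All runs stem from a simulated flask with made-up constants; scatter was added.)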